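**Retrosynthetic overview**
- The C3–Br bond is made last, by electrophilic bromination of 5,6-dibromo-1H-indole; N1–H is freed just before by removing an N1-pyrimidin-2-yl group.
- The pyrrole ring is the only ring formed. It is cut at C3–C3a and N1–C2, giving N-(3,4-dibromophenyl)pyrimidin-2-amine and vinylene carbonate as a two-carbon acetylene equivalent.
- Feature on which this rests: C2 and C3 form an unsubstituted two-carbon unit, and of the two carbons ortho to nitrogen in the benzene ring, the one that becomes C3a has a C–H neighbour (C4) while the other (C7) is wedged between C7a–N1 and C6–Br.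
- The aminopyrimidine comes from 3,4-dibromoaniline and 2-chloropyrimidine by nucleophilic aromatic substitution.

Key step: step 2

Assumption: the target is achiral, so no stereocentre has to be set. The only stereocentre on the way, in hemiaminal 6, is racemic and is destroyed by dehydration.

Step 1
Reactants: 1 3,4-dibromoaniline; 2 2-chloropyrimidine
Product: 3 N-(3,4-dibromophenyl)pyrimidin-2-amine
Conditions: p-TsOH·H2O (0.2 equiv), 1,4-dioxane, 100 °C; aq. NaHCO3 work-up
Reagents that add atoms: none
Why: Acid-catalysed nucleophilic aromatic substitution (addition–elimination), in which protonation of the pyrimidine makes its C2 electrophilic enough for the weakly nucleophilic dibromoaniline, and the aryl bromides stay untouched because no transition metal is present.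

Step 2
Reactants: 3 N-(3,4-dibromophenyl)pyrimidin-2-amine; 4 vinylene carbonate
Product: 7 5,6-dibromo-1-(pyrimidin-2-yl)-1H-indole, via arylacetaldehyde 5 (not isolated), via indolin-2-ol 6 (not isolated)
Conditions: [Cp*RhCl2]2 (4 mol %), AgSbF6 (16 mol %), NaOAc (30 mol %), 4 (1.5 equiv), ClCH2CH2Cl, 100 °C, sealed tube
Reagents that add atoms: none
Why: The cationic Cp*Rh acetate of trivalent rhodium, generated from [Cp*RhCl2]2, AgSbF6 and NaOAc, is bound by a pyrimidine nitrogen of 3 and cleaves an ortho C–H bond by carboxylate-assisted concerted metalation–deprotonation to give a six-membered rhodacycle; the alkene of 4 then inserts into the Rh–aryl bond (forming C3–C3a), beta-oxygen elimination opens the carbonate, and loss of CO2 with protonation releases arylacetaldehyde 5 and returns trivalent rhodium, so no external oxidant is needed. The anilinic N–H adds to the aldehyde carbon in a 5-exo-trig closure (forming N1–C2) to give hemiaminal 6, which dehydrates to the aromatic pyrrole ring of 7. The closest known reaction type is the Cp*Rh-catalysed, azine-directed C–H annulation of N-aryl-2-aminoazines with vinylene carbonate as an acetylene surrogate, which gives indoles unsubstituted at C2 and C3 and is here applied to a dibrominated arene. No stereocentre remains, since the carbinol carbon of racemic 6 becomes the sp2 carbon C2. The step needs site selectivity between the two ortho C–H bonds, and the bulky Cp*Rh centre should avoid the C–H flanked by nitrogen and bromine and metalate the carbon with a hydrogen neighbour, which becomes C3a. Both C–Br bonds should be carried through because trivalent rhodium does not insert into aryl bromides under these conditions.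

Step 3
Reactants: 7 5,6-dibromo-1-(pyrimidin-2-yl)-1H-indole
Product: 8 5,6-dibromo-1H-indole
Conditions: NaOEt (3 equiv), DMSO, 100 °C, N2; then H2O
Reagents that add atoms: none
Why: Nucleophilic aromatic substitution by ethoxide at the pyrimidine C2, with the indole nitrogen as leaving group, is the established way to remove an N-pyrimidyl directing group, and the unactivated aryl bromides are not expected to be substituted.

Step 4
Reactants: 8 5,6-dibromo-1H-indole
Product: 9 3,5,6-tribromo-1H-indole
Conditions: NBS (1.0 equiv), DMF, 0 °C, dark
Reagents that add atoms: N-bromosuccinimide, O=C1CCC(=O)N1Br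
Why: Electrophilic aromatic substitution at C3, the most nucleophilic position of an N–H indole, with one equivalent of NBS, while the two ring bromines deactivate the benzenoid positions so that only the pyrrole ring should react.

**Compound list**
1 | 3,4-dibromoaniline | Nc1ccc(Br)c(Br)c1 | starting material
2 | 2-chloropyrimidine | Clc1ncccn1 | starting material
3 | N-(3,4-dibromophenyl)pyrimidin-2-amine | Brc1ccc(Nc2ncccn2)cc1Br | intermediate
4 | vinylene carbonate (1,3-dioxol-2-one) | O=C1OC=CO1 | starting material
5 | 2-[4,5-dibromo-2-(pyrimidin-2-ylamino)phenyl]acetaldehyde (not isolated) | O=CCc1cc(Br)c(Br)cc1Nc1ncccn1 | intermediate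
6 | 5,6-dibromo-1-(pyrimidin-2-yl)-2,3-dihydro-1H-indol-2-ol, racemic (not isolated) | OC1Cc2cc(Br)c(Br)cc2N1c1ncccn1 | intermediate
7 | 5,6-dibromo-1-(pyrimidin-2-yl)-1H-indole | Brc1cc2ccn(-c3ncccn3)c2cc1Br | intermediate
8 | 5,6-dibromo-1H-indole | Brc1cc2cc[nH]c2cc1Br | intermediate
9 | 3,5,6-tribromo-1H-indole | Brc1cc2[nH]cc(Br)c2cc1Br | target

**Step count**
Total steps: 4. Longest linear sequence: 4 steps (1 → 3 → 7 → 8 → 9).

**Steps most likely to fail**

1. Step 2 (key step). What may go wrong:
- slow C–H metalation of the electron-poor dibromoarene;
- partial metalation at the hindered ortho position;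
- a second, pyrimidyl-directed functionalisation at C2 of the product by excess vinylene carbonate;
- stalling at the hemiaminal stage before dehydration.

Fallback, setting out from 1 and bypassing steps 1 to 3: iodination with N-iodosuccinimide in MeCN at room temperature should occur at the free, unhindered ortho position and give 4,5-dibromo-2-iodoaniline F1. Sonogashira coupling with trimethylsilylacetylene (PdCl2(PPh3)2, CuI, Et3N, THF, room temperature), selective for the C–I bond over both C–Br bonds, should give 4,5-dibromo-2-[(trimethylsilyl)ethynyl]aniline F2. K2CO3 in MeOH should remove the silyl group to give 4,5-dibromo-2-ethynylaniline F3. CuI in DMF at 110 °C (Castro-type 5-endo-dig hydroamination) should then close the pyrrole ring to 8, where the route is rejoined before step 4.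

2. Step 3. What may go wrong:
- base-induced loss of bromide from the ortho-dibromo arene in hot ethoxide/DMSO, through aryne formation or hydrodebromination, before the pyrimidyl group is cleaved;
- incomplete cleavage.

Fallback, setting out from 7: N-methylation of the pyrimidine with MeOTf in CH2Cl2 (0 °C to room temperature) should give 2-(5,6-dibromo-1H-indol-1-yl)-1-methylpyrimidin-1-ium trifluoromethanesulfonate F4. Its C2 is far more electrophilic, so NaOH in MeOH/H2O at room temperature to 50 °C should release the indole by the quaternisation–hydrolysis sequence used for N-azinyl directing groups. This returns to the route at 8.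

3. Step 4. What may go wrong:
- over-bromination at C2;
- acid- or light-induced decomposition of the N–H 3-bromoindole during isolation.

Fallback, setting out from 8: N-silylation (NaH, triisopropylsilyl chloride, THF, 0 °C) should give 5,6-dibromo-1-(triisopropylsilyl)-1H-indole F5, in which the bulky silyl group shields C2. NBS in THF at −78 °C should then give the stable, chromatographable 3,5,6-tribromo-1-(triisopropylsilyl)-1H-indole F6. Tetrabutylammonium fluoride in THF at 0 °C should remove the silyl group and arrive at 9.

**Further compounds**
F1 | step 2 | 4,5-dibromo-2-iodoaniline | Nc1cc(Br)c(Br)cc1I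
F2 | step 2 | 4,5-dibromo-2-[(trimethylsilyl)ethynyl]aniline | C[Si](C)(C)C#Cc1cc(Br)c(Br)cc1N
F3 | step 2 | 4,5-dibromo-2-ethynylaniline | C#Cc1cc(Br)c(Br)cc1N
F4 | step 3 | 2-(5,6-dibromo-1H-indol-1-yl)-1-methylpyrimidin-1-ium trifluoromethanesulfonate | C[n+]1cccnc1-n1ccc2cc(Br)c(Br)cc21.[O-]S(=O)(=O)C(F)(F)F
F5 | step 4 | 5,6-dibromo-1-(triisopropylsilyl)-1H-indole | CC(C)[Si](C(C)C)(C(C)C)n1ccc2cc(Br)c(Br)cc21
F6 | step 4 | 3,5,6-tribromo-1-(triisopropylsilyl)-1H-indole | CC(C)[Si](C(C)C)(C(C)C)n1cc(Br)c2cc(Br)c(Br)cc21
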